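**Retrosynthetic overview**
- The target comes from a protected ring A benzaldehyde. The C1 formyl group is put in last, by lithiation of the one ring CH that lies between the C2 and C6 oxygens, followed by unmasking of the acid and the phenols.
- Ring A is built, not substituted. Its para oxygens on C3 and C6, the third oxygen on C2 beside C3, and the C4–H next to chain-bearing C5 are the pattern that a 4-alkenyl-4-hydroxy-3-alkoxycyclobut-2-enone hands to a benzene ring on heating (new bond C5–C6; the cyclobutenone CH becomes C1).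
- The cyclobutenone comes from an (E)-alkenyllithium (future C4, C5 and chain C1'–C12') and 3-isopropoxycyclobutenedione, itself made from diisopropyl squarate.
- The chain comes from farnesyl acetate: oxidation of the terminal (E)-methyl to the enoic acid, asymmetric hydrogenation for (S)-C11', acid masked as a bicyclic orthoester, ethynyl extension at C1', hydrozirconation–iodination.
- Ring order: ring A is the only ring and is closed in step 13.

Key step: step 13

Assumption: Ru(OAc)2[(S)-H8-BINAP] is taken to give the (S)-acid, as it does with (E)-2-methylbut-2-enoic acid; if the sense proves opposite, the (R)-ligand is used.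

Numbering and abbreviation: ring carbons C1–C6 and chain carbons C1'–C12' as in the target (C1 formyl-bearing, C5 chain-bearing, C1' benzylic, C11' the stereocentre, C12' the carboxyl carbon). OBO = 4-methyl-2,6,7-trioxabicyclo[2.2.2]octan-1-yl. Orthoester-bearing compounds are chromatographed on Et3N-deactivated silica.

**Step 1**
Reactants: 1 (2E,6E)-farnesyl acetate
Product: 2 (2E,6E,10E)-12-hydroxyfarnesyl acetate
Conditions: SeO2 (0.1 equiv), t-BuOOH (3 equiv), salicylic acid (0.1 equiv), CH2Cl2, rt; stop at partial conversion, recycle 1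
Reagents that add atoms: tert-butyl hydroperoxide, CC(C)(C)OO
Why: SeO2-catalysed allylic oxidation (Riley oxidation, ene reaction then [2,3]-sigmatropic shift) should hydroxylate the (E)-methyl group of the terminal, most electron-rich trisubstituted alkene, the alkene next to the acetate being deactivated.

**Step 2**
Reactants: 2 (2E,6E,10E)-12-hydroxyfarnesyl acetate
Product: 3 (2E,6E,10E)-3,7,11-trimethyl-12-oxododeca-2,6,10-trien-1-yl acetate
Conditions: MnO2 (activated, 15 equiv), CH2Cl2, rt
Reagents that add atoms: none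
Why: Heterogeneous MnO2 oxidation is selective for the allylic alcohol, should keep the (E)-geometry, and also collects any enal already formed in step 1.

**Step 3**
Reactants: 3 (2E,6E,10E)-3,7,11-trimethyl-12-oxododeca-2,6,10-trien-1-yl acetate
Product: 4 (2E,6E,10E)-12-acetoxy-2,6,10-trimethyldodeca-2,6,10-trienoic acid
Conditions: NaClO2, NaH2PO4, 2-methyl-2-butene, t-BuOH/H2O, 0 °C to rt
Reagents that add atoms: sodium chlorite, [Na+].[O-]Cl=O
Why: Pinnick oxidation converts the enal to the enoic acid without touching the alkenes or the acetate, the 2-methyl-2-butene trapping the hypochlorous acid that would otherwise add to the trisubstituted alkenes.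

**Step 4**
Reactants: 4 (2E,6E,10E)-12-acetoxy-2,6,10-trimethyldodeca-2,6,10-trienoic acid
Product: 5 (2S,6E,10E)-12-acetoxy-2,6,10-trimethyldodeca-6,10-dienoic acid
Conditions: H2 (4 atm), Ru(OAc)2[(S)-H8-BINAP] (0.5 mol%), MeOH, rt
Reagents that add atoms: none
Why: Carboxylate-directed Ru–BINAP-type asymmetric hydrogenation reduces only the conjugated, carboxylate-chelated C10'=C11' alkene and sets C11' by hydrogen delivery to the face chosen by the (S)-ligand, which gives (S)-2-methylalkanoic acids from (E)-2-methylalk-2-enoic acids, while the two isolated alkenes and the allylic acetate carry no directing group and should remain.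

**Step 5**
Reactants: 5 (2S,6E,10E)-12-acetoxy-2,6,10-trimethyldodeca-6,10-dienoic acid; 6 3-methyl-3-oxetanemethanol
Product: 7 (3-methyloxetan-3-yl)methyl (2S,6E,10E)-12-acetoxy-2,6,10-trimethyldodeca-6,10-dienoate
Conditions: DCC, DMAP (cat.), CH2Cl2, 0 °C to rt
Reagents that add atoms: none
Why: Steglich esterification at 0 °C joins the acid to the oxetane alcohol under neutral conditions that should not epimerise the weakly acidic C11' centre.

**Step 6**
Reactants: 7 (3-methyloxetan-3-yl)methyl (2S,6E,10E)-12-acetoxy-2,6,10-trimethyldodeca-6,10-dienoate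
Product: 8 (2E,6E,11S)-3,7-dimethyl-11-(OBO)dodeca-2,6-dien-1-yl acetate
Conditions: BF3·OEt2 (0.25 equiv), CH2Cl2, −15 °C; Et3N quench
Reagents that add atoms: none
Why: Lewis acid-catalysed oxetane ester rearrangement, in which BF3 opens the oxetane with participation of the ester carbonyl oxygen to a dioxanylium ion that the freed alkoxide closes to the bridged orthoester, and the low temperature and substoichiometric acid should spare the alkenes and the allylic acetate.

**Step 7**
Reactants: 8 (2E,6E,11S)-3,7-dimethyl-11-(OBO)dodeca-2,6-dien-1-yl acetate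
Product: 9 (2E,6E,11S)-3,7-dimethyl-11-(OBO)dodeca-2,6-dien-1-ol
Conditions: K2CO3 (cat.), MeOH, rt
Reagents that add atoms: none
Why: Base-catalysed transesterification (methanolysis) removes the acetate, the orthoester being inert to carbonate and methoxide.

**Step 8**
Reactants: 9 (2E,6E,11S)-3,7-dimethyl-11-(OBO)dodeca-2,6-dien-1-ol
Product: 10 (2E,6E,11S)-1-bromo-3,7-dimethyl-11-(OBO)dodeca-2,6-diene
Conditions: CBr4, PPh3, 2,6-lutidine (0.2 equiv), CH2Cl2, −20 to 0 °C; used crude
Reagents that add atoms: carbon tetrabromide, BrC(Br)(Br)Br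
Why: The Appel reaction converts the primary allylic alcohol to the bromide by SN2 displacement of the oxyphosphonium ion under essentially neutral conditions that the orthoester tolerates, without allylic transposition.

**Step 9**
Reactants: 10 (2E,6E,11S)-1-bromo-3,7-dimethyl-11-(OBO)dodeca-2,6-diene; 11 ethynylmagnesium bromide
Product: 12 (4E,8E,13S)-5,9-dimethyl-13-(OBO)tetradeca-4,8-dien-1-yne
Conditions: 11 (3 equiv, 0.5 M in THF), CuBr·SMe2 (10 mol%), THF, 0 °C to rt
Reagents that add atoms: none
Why: Copper-catalysed coupling of an alkynyl Grignard reagent with a primary allylic bromide should go at the unhindered C1' terminus (SN2 and not SN2', which would have to build a quaternary carbon) and give the skipped enyne with the (E)-alkene intact, the excess of 11 preventing a second allylation of the product acetylide.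

**Step 10**
Reactants: 12 (4E,8E,13S)-5,9-dimethyl-13-(OBO)tetradeca-4,8-dien-1-yne
Product: 14 (1E,4E,8E,13S)-1-iodo-5,9-dimethyl-13-(OBO)tetradeca-1,4,8-triene, via alkenylzirconocene chloride 13 (not isolated)
Conditions: Cp2Zr(H)Cl (1.2 equiv), THF, rt, dark; then I2 (1.2 equiv), THF, 0 °C; Na2S2O3 aq.
Reagents that add atoms: iodine, [I][I]; Cp2Zr(H)Cl, [H][Zr](Cl)(C1C=CC=C1)C1C=CC=C1 (its zirconium remains only in 13)
Why: Hydrozirconation adds Zr–H syn across the terminal alkyne with zirconium at the terminal carbon much faster than it touches trisubstituted alkenes, and iodinolysis of the C–Zr bond with retention gives the (E)-iodoalkene.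

**Step 11**
Reactants: 15 diisopropyl squarate
Product: 17 3-isopropoxycyclobut-3-ene-1,2-dione, via hydroxycyclobutenone 16 (not isolated)
Conditions: LiAlH(OtBu)3 (1.05 equiv), THF, −78 to −20 °C; then 6 M HCl aq., CH2Cl2, 0 °C to rt
Reagents that add atoms: none
Why: Mono 1,2-reduction of one squarate carbonyl by the bulky hydride (the remaining carbonyl becomes a deactivated vinylogous ester) is followed by acid-induced ionisation of the allylic carbinol to an alkoxy-stabilised cation whose hydrolysis expels isopropanol, a 1,3-carbonyl transposition that gives the semisquarate.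

**Step 12**
Reactants: 14 (1E,4E,8E,13S)-1-iodo-5,9-dimethyl-13-(OBO)tetradeca-1,4,8-triene; 17 3-isopropoxycyclobut-3-ene-1,2-dione
Product: 19 4-hydroxy-3-isopropoxy-4-[(1E,4E,8E,13S)-5,9-dimethyl-13-(OBO)tetradeca-1,4,8-trien-1-yl]cyclobut-2-en-1-one, via alkenyllithium 18 (not isolated)
Conditions: t-BuLi (2.05 equiv), Et2O, −78 °C; cannulated into 17 (1.2 equiv), THF, −78 °C; H2O quench at −78 °C, pH 7 buffer wash
Reagents that add atoms: tert-butyllithium, [Li]C(C)(C)C (its lithium remains only in 18)
Why: Iodine–lithium exchange proceeds with retention of the (E)-geometry, and the alkenyllithium adds 1,2 to the ketone-like carbonyl next to the isopropoxy-bearing carbon and not to the other carbonyl, which is a vinylogous ester, as is the rule for 3-alkoxycyclobutenediones, while the new carbinol centre forms unselectively, which is of no consequence because it becomes an arene carbon in step 13.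

**Step 13**
Reactants: 19 4-hydroxy-3-isopropoxy-4-[(1E,4E,8E,13S)-5,9-dimethyl-13-(OBO)tetradeca-1,4,8-trien-1-yl]cyclobut-2-en-1-one
Product: 22 2-isopropoxy-5-[(2E,6E,11S)-3,7-dimethyl-11-(OBO)dodeca-2,6-dien-1-yl]benzene-1,4-diol, via dienylketene 20 (not isolated), via cyclohexadienone 21 (not isolated)
Conditions: toluene (degassed, 0.02 M), 110 °C, Ar (p-xylene, 138 °C if slow); concentrated under Ar and used at once
Reagents that add atoms: none
Why: Heating opens the cyclobutenone by conrotatory 4π electrocyclic cleavage of the bond between the carbonyl carbon and the carbinol carbon, the hydroxyl turning outward (torquoselectivity of a donor substituent) so that the alkenyl group comes to lie cis to the ketene in dienylketene 20. Disrotatory 6π electrocyclisation then joins the ketene carbon (future C6) to the far alkenyl carbon (future C5) and closes the six-membered ring A as cyclohexadienone 21, whose enolisation gives the aromatic hydroquinone 22; this is the Moore rearrangement of 4-alkenyl-4-hydroxycyclobutenones, applied here to a 2-unsubstituted 3-alkoxy ring that carries a 1,4-dienyl group. No stereocentre is created, because the carbinol carbon and the transient sp3 C5 both end as arene carbons, and the remote (S)-centre, flanked by a non-enolisable orthoester, is not involved. The selectivity needed is regiochemical and is fixed by the connectivity of 19: the isopropoxy carbon is bonded to the carbinol carbon, so the ether must appear ortho to the C3 hydroxyl and para to the chain, and the outward rotation of the hydroxyl is what turns the alkene toward the ketene. The skipped diene, the trisubstituted alkenes and the orthoester have no thermal pathway under neutral conditions at this temperature, and oxygen is excluded because the product is an electron-rich hydroquinone.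

**Step 14**
Reactants: 22 2-isopropoxy-5-[(2E,6E,11S)-3,7-dimethyl-11-(OBO)dodeca-2,6-dien-1-yl]benzene-1,4-diol
Product: 23 1-isopropoxy-2,5-bis(methoxymethoxy)-4-[(2E,6E,11S)-3,7-dimethyl-11-(OBO)dodeca-2,6-dien-1-yl]benzene
Conditions: NaH (2.5 equiv), MOMCl (2.5 equiv), DMF, 0 °C, Ar
Reagents that add atoms: chloromethyl methyl ether, COCCl
Why: Williamson etherification of both phenoxides with MOMCl masks the oxidation-prone hydroquinone and places on C3 and C6 the acetal groups that direct the next lithiation, the orthoester being stable to NaH.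

**Step 15**
Reactants: 23 1-isopropoxy-2,5-bis(methoxymethoxy)-4-[(2E,6E,11S)-3,7-dimethyl-11-(OBO)dodeca-2,6-dien-1-yl]benzene
Product: 25 2-isopropoxy-3,6-bis(methoxymethoxy)-5-[(2E,6E,11S)-3,7-dimethyl-11-(OBO)dodeca-2,6-dien-1-yl]benzaldehyde, via aryllithium 24 (not isolated)
Conditions: n-BuLi (1.3 equiv), TMEDA (1.3 equiv), THF, −20 to 0 °C; then DMF (3 equiv), −78 to 0 °C; H2O
Reagents that add atoms: N,N-dimethylformamide, CN(C)C=O; n-butyllithium, [Li]CCCC (its lithium remains only in 24)
Why: Directed ortho-metalation, in which the C1 hydrogen lies between the C2 isopropoxy and the C6 methoxymethoxy groups and is therefore removed in preference to C4–H, which has only one ether neighbour, and to the C1' methylene, after which the aryllithium is formylated by DMF while the orthoester shields C12' and leaves no enolisable hydrogen at C11'.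

**Step 16**
Reactants: 25 2-isopropoxy-3,6-bis(methoxymethoxy)-5-[(2E,6E,11S)-3,7-dimethyl-11-(OBO)dodeca-2,6-dien-1-yl]benzaldehyde
Product: 27 (2S,6E,10E)-12-[3-formyl-4-isopropoxy-2,5-bis(methoxymethoxy)phenyl]-2,6,10-trimethyldodeca-6,10-dienoic acid, via dihydroxy ester 26 (not isolated)
Conditions: 0.1 M NaHSO4 aq., DME, 0 °C, 20 min; then 1 M LiOH aq., rt; then 1 M HCl to pH 4, 0 °C
Reagents that add atoms: water, O
Why: The orthoester is unmasked in two stages, mild aqueous acid opening it to the monoester of the triol and hydroxide then saponifying that ester, at a point where all three phenol oxygens are still etherified so that base never meets a free polyphenol, and these mild conditions should not epimerise C11'.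

**Step 17**
Reactants: 27 (2S,6E,10E)-12-[3-formyl-4-isopropoxy-2,5-bis(methoxymethoxy)phenyl]-2,6,10-trimethyldodeca-6,10-dienoic acid
Product: 28 CNP0180353.1, (2S,6E,10E)-12-(3-formyl-2,4,5-trihydroxyphenyl)-2,6,10-trimethyldodeca-6,10-dienoic acid
Conditions: BCl3 (1 M in CH2Cl2, 6 equiv), CH2Cl2, −78 to −40 °C, Ar; MeOH then pH 5 buffer at −78 °C
Reagents that add atoms: none
Why: BCl3 ether cleavage, in which boron chelated between the formyl oxygen and the flanking C2 and C6 ether oxygens cleaves the isopropyl and acetal groups at low temperature (the C3 acetal is cleaved as readily), the phenols stay as borates until the cold buffered quench, and at −78 °C the trisubstituted alkenes and the C11' centre should not be affected.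

**Compound list**
1 | (2E,6E)-farnesyl acetate | CC(=O)OC/C=C(\C)CC/C=C(\C)CCC=C(C)C | starting material
2 | (2E,6E,10E)-12-hydroxyfarnesyl acetate [(2E,6E,10E)-12-hydroxy-3,7,11-trimethyldodeca-2,6,10-trien-1-yl acetate] | CC(=O)OC/C=C(\C)CC/C=C(\C)CC/C=C(\C)CO | intermediate
3 | (2E,6E,10E)-3,7,11-trimethyl-12-oxododeca-2,6,10-trien-1-yl acetate | CC(=O)OC/C=C(\C)CC/C=C(\C)CC/C=C(\C)C=O | intermediate
4 | (2E,6E,10E)-12-acetoxy-2,6,10-trimethyldodeca-2,6,10-trienoic acid | CC(=O)OC/C=C(\C)CC/C=C(\C)CC/C=C(\C)C(=O)O | intermediate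
5 | (2S,6E,10E)-12-acetoxy-2,6,10-trimethyldodeca-6,10-dienoic acid | CC(=O)OC/C=C(\C)CC/C=C(\C)CCC[C@H](C)C(=O)O | intermediate
6 | 3-methyl-3-oxetanemethanol | CC1(CO)COC1 | starting material
7 | (3-methyloxetan-3-yl)methyl (2S,6E,10E)-12-acetoxy-2,6,10-trimethyldodeca-6,10-dienoate | CC(=O)OC/C=C(\C)CC/C=C(\C)CCC[C@H](C)C(=O)OCC1(C)COC1 | intermediate
8 | (2E,6E,11S)-3,7-dimethyl-11-(4-methyl-2,6,7-trioxabicyclo[2.2.2]octan-1-yl)dodeca-2,6-dien-1-yl acetate | CC(=O)OC/C=C(\C)CC/C=C(\C)CCC[C@H](C)C12OCC(C)(CO1)CO2 | intermediate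
9 | (2E,6E,11S)-3,7-dimethyl-11-(OBO)dodeca-2,6-dien-1-ol | OC/C=C(\C)CC/C=C(\C)CCC[C@H](C)C12OCC(C)(CO1)CO2 | intermediate
10 | (2E,6E,11S)-1-bromo-3,7-dimethyl-11-(OBO)dodeca-2,6-diene | BrC/C=C(\C)CC/C=C(\C)CCC[C@H](C)C12OCC(C)(CO1)CO2 | intermediate
11 | ethynylmagnesium bromide | C#C[Mg]Br | starting material
12 | (4E,8E,13S)-5,9-dimethyl-13-(OBO)tetradeca-4,8-dien-1-yne | C#CC/C=C(\C)CC/C=C(\C)CCC[C@H](C)C12OCC(C)(CO1)CO2 | intermediate
13 | chlorobis(cyclopentadienyl)[(1E,4E,8E,13S)-5,9-dimethyl-13-(OBO)tetradeca-1,4,8-trien-1-yl]zirconium | Cl[Zr](/C=C/C/C=C(\C)CC/C=C(\C)CCC[C@H](C)C12OCC(C)(CO1)CO2)(C1C=CC=C1)C1C=CC=C1 | intermediate (not isolated)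
14 | (1E,4E,8E,13S)-1-iodo-5,9-dimethyl-13-(OBO)tetradeca-1,4,8-triene | I/C=C/C/C=C(\C)CC/C=C(\C)CCC[C@H](C)C12OCC(C)(CO1)CO2 | intermediate
15 | diisopropyl squarate (3,4-diisopropoxycyclobut-3-ene-1,2-dione) | CC(C)OC1=C(OC(C)C)C(=O)C1=O | starting material
16 | 4-hydroxy-2,3-diisopropoxycyclobut-2-en-1-one (racemic) | CC(C)OC1=C(OC(C)C)C(O)C1=O | intermediate (not isolated)
17 | 3-isopropoxycyclobut-3-ene-1,2-dione | CC(C)OC1=CC(=O)C1=O | intermediate
18 | [(1E,4E,8E,13S)-5,9-dimethyl-13-(OBO)tetradeca-1,4,8-trien-1-yl]lithium | [Li]/C=C/C/C=C(\C)CC/C=C(\C)CCC[C@H](C)C12OCC(C)(CO1)CO2 | intermediate (not isolated)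
19 | 4-hydroxy-3-isopropoxy-4-[(1E,4E,8E,13S)-5,9-dimethyl-13-(OBO)tetradeca-1,4,8-trien-1-yl]cyclobut-2-en-1-one (both configurations at the carbinol carbon) | O=C1C=C(OC(C)C)C1(O)/C=C/C/C=C(\C)CC/C=C(\C)CCC[C@H](C)C23OCC(C)(CO2)CO3 | intermediate
20 | (3Z,5E,8E,12E,17S)-4-hydroxy-3-isopropoxy-9,13-dimethyl-17-(OBO)octadeca-1,3,5,8,12-pentaen-1-one (dienylketene) | O=C=C/C(OC(C)C)=C(O)\C=C\C/C=C(\C)CC/C=C(\C)CCC[C@H](C)C12OCC(C)(CO1)CO2 | intermediate (not isolated)
21 | 4-hydroxy-3-isopropoxy-6-[(2E,6E,11S)-3,7-dimethyl-11-(OBO)dodeca-2,6-dien-1-yl]cyclohexa-2,4-dien-1-one (both configurations at C6 of the ring) | O=C1C=C(OC(C)C)C(O)=CC1C/C=C(\C)CC/C=C(\C)CCC[C@H](C)C23OCC(C)(CO2)CO3 | intermediate (not isolated)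
22 | 2-isopropoxy-5-[(2E,6E,11S)-3,7-dimethyl-11-(OBO)dodeca-2,6-dien-1-yl]benzene-1,4-diol | CC(C)Oc1cc(O)c(C/C=C(\C)CC/C=C(\C)CCC[C@H](C)C23OCC(C)(CO2)CO3)cc1O | intermediate
23 | 1-isopropoxy-2,5-bis(methoxymethoxy)-4-[(2E,6E,11S)-3,7-dimethyl-11-(OBO)dodeca-2,6-dien-1-yl]benzene | CC(C)Oc1cc(OCOC)c(C/C=C(\C)CC/C=C(\C)CCC[C@H](C)C23OCC(C)(CO2)CO3)cc1OCOC | intermediate
24 | aryllithium of 23, lithium on the ring carbon between the isopropoxy and a methoxymethoxy group (future C1) | CC(C)Oc1c([Li])c(OCOC)c(C/C=C(\C)CC/C=C(\C)CCC[C@H](C)C23OCC(C)(CO2)CO3)cc1OCOC | intermediate (not isolated)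
25 | 2-isopropoxy-3,6-bis(methoxymethoxy)-5-[(2E,6E,11S)-3,7-dimethyl-11-(OBO)dodeca-2,6-dien-1-yl]benzaldehyde | CC(C)Oc1c(C=O)c(OCOC)c(C/C=C(\C)CC/C=C(\C)CCC[C@H](C)C23OCC(C)(CO2)CO3)cc1OCOC | intermediate
26 | 3-hydroxy-2-(hydroxymethyl)-2-methylpropyl (2S,6E,10E)-12-[3-formyl-4-isopropoxy-2,5-bis(methoxymethoxy)phenyl]-2,6,10-trimethyldodeca-6,10-dienoate | CC(C)Oc1c(C=O)c(OCOC)c(C/C=C(\C)CC/C=C(\C)CCC[C@H](C)C(=O)OCC(C)(CO)CO)cc1OCOC | intermediate (not isolated)
27 | (2S,6E,10E)-12-[3-formyl-4-isopropoxy-2,5-bis(methoxymethoxy)phenyl]-2,6,10-trimethyldodeca-6,10-dienoic acid | CC(C)Oc1c(C=O)c(OCOC)c(C/C=C(\C)CC/C=C(\C)CCC[C@H](C)C(=O)O)cc1OCOC | intermediate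
28 | CNP0180353.1, (2S,6E,10E)-12-(3-formyl-2,4,5-trihydroxyphenyl)-2,6,10-trimethyldodeca-6,10-dienoic acid | C/C(=C\Cc1cc(O)c(O)c(C=O)c1O)CC/C=C(\C)CCC[C@H](C)C(=O)O | target

**Step count**
Total: 17 steps. Longest linear sequence: 16 steps (steps 1–10 and 12–17, from 1); step 11 is a one-step branch from 15.

**Steps most likely to fail**

Step 13. The dienylketene may be diverted before it cyclises (acylation of hydroxyl groups of other molecules, oligomerisation), or the hydroquinone may be oxidised during heating; the combination of a 2-unsubstituted ring with a skipped-diene substituent has no direct analogue. The fallback sets out from 12 and uses the alkynyl form of the same ring expansion. Deprotonation of 12 with n-BuLi (THF, −78 °C) gives the lithium acetylide F1, which adds to 17 at the same carbonyl to give the 4-alkynyl-4-hydroxy-3-isopropoxycyclobutenone F2. Heating F2 in toluene or p-xylene should give, through the (alkynylvinyl)ketene, a ring-closed diradical and hydrogen transfer from the hydroxyl, the air-stable 2-isopropoxy-5-alkyl-1,4-benzoquinone F3. Reduction with Na2S2O4 (Et2O/H2O) comes back to the route at 22; this path also makes steps 10 and 12 unnecessary.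

Step 15. Lateral deprotonation at the benzylic and allylic C1' methylene, which sits ortho to the C6 ether, or metalation at C4 could compete with metalation at C1 and lead to formylation at the wrong carbon. The fallback sets out from 19 and avoids any aryllithium. The carbinol is protected (MOMCl, iPr2NEt, Bu4NI, CH2Cl2, 40 °C) as the 4-(methoxymethoxy)cyclobutenone F4. Ring expansion of F4 in toluene at 110 °C gives the mono-protected hydroquinone F5, in which only the C6 hydroxyl (from the ketene oxygen) is free. Magnesium-mediated ortho-formylation (MgCl2, Et3N, paraformaldehyde, THF, reflux) can then occur only at C1, because the other position ortho to that hydroxyl is C5, and gives the salicylaldehyde F6. Etherification of the C6 hydroxyl (NaH, MOMCl, DMF) comes back to the route at 25.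

Step 17. The boron halide may damage the chain during ether cleavage, by hydrochlorination or cation–olefin cyclisation of the trisubstituted alkenes, or by ring closure of the C6 oxygen onto C3' to a chroman during the quench. The fallback sets out from 22 and removes the isopropyl group before the aldehyde is made, so that the last step needs only dilute protic acid.
- Ag2O (Et2O, MgSO4, rt) oxidises 22 to the quinone F3.
- The isopropoxy group, now part of a vinylogous ester, is exchanged by addition–elimination with dilute LiOH (THF/H2O, 0 °C, then pH 5 buffer) to give the hydroxyquinone F7.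
- Na2S2O4 reduces F7 to the benzenetriol F8, which is etherified at once (NaH, MOMCl, DMF) to the tris(methoxymethyl) ether F9.
- n-BuLi/TMEDA lithiates F9 between the C2 and C6 ethers to the aryllithium F10, and DMF gives the aldehyde F11.
- NaHSO4 aq. and then LiOH convert F11 through the dihydroxy ester F12 into the acid F13.
- HCl in MeOH at rt removes the three acetal groups and comes back to the route at 28.

Further compounds
F1 | step 13 | lithium acetylide of 12, [(4E,8E,13S)-5,9-dimethyl-13-(OBO)tetradeca-4,8-dien-1-yn-1-yl]lithium | [Li]C#CC/C=C(\C)CC/C=C(\C)CCC[C@H](C)C12OCC(C)(CO1)CO2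
F2 | step 13 | 4-hydroxy-3-isopropoxy-4-[(4E,8E,13S)-5,9-dimethyl-13-(OBO)tetradeca-4,8-dien-1-yn-1-yl]cyclobut-2-en-1-one (both configurations at the carbinol carbon) | O=C1C=C(OC(C)C)C1(O)C#CC/C=C(\C)CC/C=C(\C)CCC[C@H](C)C23OCC(C)(CO2)CO3
F3 | step 13 | 2-isopropoxy-5-[(2E,6E,11S)-3,7-dimethyl-11-(OBO)dodeca-2,6-dien-1-yl]cyclohexa-2,5-diene-1,4-dione | O=C1C=C(OC(C)C)C(=O)C=C1C/C=C(\C)CC/C=C(\C)CCC[C@H](C)C23OCC(C)(CO2)CO3
F4 | step 15 | 3-isopropoxy-4-(methoxymethoxy)-4-[(1E,4E,8E,13S)-5,9-dimethyl-13-(OBO)tetradeca-1,4,8-trien-1-yl]cyclobut-2-en-1-one (both configurations at C4) | O=C1C=C(OC(C)C)C1(OCOC)/C=C/C/C=C(\C)CC/C=C(\C)CCC[C@H](C)C23OCC(C)(CO2)CO3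
F5 | step 15 | 5-isopropoxy-4-(methoxymethoxy)-2-[(2E,6E,11S)-3,7-dimethyl-11-(OBO)dodeca-2,6-dien-1-yl]phenol | CC(C)Oc1cc(O)c(C/C=C(\C)CC/C=C(\C)CCC[C@H](C)C23OCC(C)(CO2)CO3)cc1OCOC
F6 | step 15 | 6-hydroxy-2-isopropoxy-3-(methoxymethoxy)-5-[(2E,6E,11S)-3,7-dimethyl-11-(OBO)dodeca-2,6-dien-1-yl]benzaldehyde | CC(C)Oc1c(C=O)c(O)c(C/C=C(\C)CC/C=C(\C)CCC[C@H](C)C23OCC(C)(CO2)CO3)cc1OCOC
F7 | step 17 | 2-hydroxy-5-[(2E,6E,11S)-3,7-dimethyl-11-(OBO)dodeca-2,6-dien-1-yl]cyclohexa-2,5-diene-1,4-dione | O=C1C=C(O)C(=O)C=C1C/C=C(\C)CC/C=C(\C)CCC[C@H](C)C23OCC(C)(CO2)CO3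
F8 | step 17 | 5-[(2E,6E,11S)-3,7-dimethyl-11-(OBO)dodeca-2,6-dien-1-yl]benzene-1,2,4-triol | Oc1cc(O)c(C/C=C(\C)CC/C=C(\C)CCC[C@H](C)C23OCC(C)(CO2)CO3)cc1O
F9 | step 17 | 1,2,4-tris(methoxymethoxy)-5-[(2E,6E,11S)-3,7-dimethyl-11-(OBO)dodeca-2,6-dien-1-yl]benzene | COCOc1cc(OCOC)c(C/C=C(\C)CC/C=C(\C)CCC[C@H](C)C23OCC(C)(CO2)CO3)cc1OCOC
F10 | step 17 | aryllithium of F9, lithium on the ring carbon between two methoxymethoxy groups (future C1) | COCOc1c([Li])c(OCOC)c(C/C=C(\C)CC/C=C(\C)CCC[C@H](C)C23OCC(C)(CO2)CO3)cc1OCOC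
F11 | step 17 | 2,3,6-tris(methoxymethoxy)-5-[(2E,6E,11S)-3,7-dimethyl-11-(OBO)dodeca-2,6-dien-1-yl]benzaldehyde | COCOc1c(C=O)c(OCOC)c(C/C=C(\C)CC/C=C(\C)CCC[C@H](C)C23OCC(C)(CO2)CO3)cc1OCOC
F12 | step 17 | 3-hydroxy-2-(hydroxymethyl)-2-methylpropyl (2S,6E,10E)-12-[3-formyl-2,4,5-tris(methoxymethoxy)phenyl]-2,6,10-trimethyldodeca-6,10-dienoate | COCOc1c(C=O)c(OCOC)c(C/C=C(\C)CC/C=C(\C)CCC[C@H](C)C(=O)OCC(C)(CO)CO)cc1OCOC
F13 | step 17 | (2S,6E,10E)-12-[3-formyl-2,4,5-tris(methoxymethoxy)phenyl]-2,6,10-trimethyldodeca-6,10-dienoic acid | COCOc1c(C=O)c(OCOC)c(C/C=C(\C)CC/C=C(\C)CCC[C@H](C)C(=O)O)cc1OCOC
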